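Take the ratio of two amounts of D: what was lost to something other than E, over the surplus charged beyond G.

| flask | G | D | temperature | remark | time |
|---|---|---|---|---|---|
| Monday's | 0.14 M | 0.168 M | 25 °C | the very flask that is asked about, followed so far |  |
| Saturday's | 0.14 M | 0.168 M | 10 °C | run made earlier |  |
| flask | 0.14 M | 0.168 M | 25 °C |  | 5.0 d |

| run | time / d | E / % | G / % |
|---|---|---|---|
| Monday's | 0.625 | 84.4 | 0.9 |
| Monday's | 1.25 | 86.3 | 0 |
| Monday's | 2.00 | 85.4 | 0 |
| Monday's | 3.00 | 85.3 | 0.5 |
| Monday's | 4.00 | 84.9 | 0 |
| Monday's | 5.00 | 86.4 | 0.7 |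
| Saturday's | 1.25 | 100.6 | 0 |
| Saturday's | 2.50 | 97.5 | 0 |
| Saturday's | 4.00 | 100.8 | 0 |
| Saturday's | 6.00 | 99.6 | 0.4 |
| Saturday's | 8.00 | 99.6 | 0.6 |
| Saturday's | 10.0 | 100.4 | 0.5 |

(standard deviation of a reading: 1 percentage point)

- additions bring no volume worth counting
- at the start none of G is in solution
- a reading or a percentage of E counts all its forms, free or not

- autumn: at 5.0 d raise the temperature by 15 K, then wait 10 d
- noon: change nothing and wait 10 d more
- spring: at 5.0 d add D, 100% of the amount charged, then wait 10 d

* E, in percent of the G first charged, at 5.0 d
* the option that brings most further E ("none" if no option brings more than 2 percentage points) (autumn / noon / spring / none)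
* E present, in percent of the G first charged, after autumn
* E present, in percent of the G first charged, after spring

Read Monday's run at 25 °C: E lies flat from the first reading at a mean of 85.4%, and G reads near zero. But G starts undissolved, so that zero may say only that the solid went, not that it became E. Saturday's run at 10 °C, with the same charge, reads 100.4% of E at 10.0 d, so take one D per E. The surplus is then 0.0280 M.

Suppose the flat line marks free D at zero, with D as the limiting reagent. Then Monday's flask lost 0.0484 M of D, and the overdraft, lost D over surplus D, is 1.73. That is more than one, so on this supposition E stops short in Monday's flask and the rest of G waits dissolved.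

Commit to this reckoning of my own: waiting and heating add nothing, since neither brings D. Spring should lift E to about full, since the waiting G needs 0.0204 M of D, less than the 0.168 M added.

The forecast gives 85.5% now, 85.5% after autumn, 85.5% after spring and none as best, holding that “waiting, heating or adding D has nothing to convert”. My reckoning parts from it at spring.

The flask gives 84.6% at 5.0 d, 84.6% after autumn and 100% after spring, so the best option is spring, with a gain of 15 percentage points.

    D → X (k = 2.30 × 10⁻⁵ s⁻¹, Ea = 109 kJ mol⁻¹)
    Z ⇌ E, rate k2*(cs2 - [E]) while solid is left; crystals form when [E] > cs2 (solubility = 0.0540 M, k = 0.0130 s⁻¹)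
    Q + D → E (k = 0.0230 L mol⁻¹ s⁻¹, Ea = 64.0 kJ mol⁻¹)
    G ⇌ Q, rate k4*(cs4 - [Q]) while solid is left; crystals form when [Q] > cs4 (solubility = 0.0930 M, k = 4.90 × 10⁻⁵ s⁻¹)
    (constants at 25 °C)

At 5.00 d the flask holds Q 15.4%, free D 0% and X 0.0496 M, so an overdraft of 1.73 left that Q waiting for D. Take the path from D to X away and E goes from 84.6% to 100%. Now try the neighbour flask with 0.084 M of G: its surplus is 0.0840 M and its X at 5.00 d is 0.0840 M, so its overdraft is 1.00, about one, and that flask gives 100%.

The readings were generated by integration from invented constants; noise was put on by code.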